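A direct plan would cut the depside ester bond. 5-Methylbenzene-1,2,3-triol A1 would be carboxylated under Kolbe–Schmitt conditions to 2,3,4-trihydroxy-6-methylbenzoic acid A2, and A2 would be joined, unprotected, to the 4-hydroxyl of methyl 2,4-dihydroxy-3,6-dimethylbenzoate A3, for instance with an arylboronic acid as transient mask and activator.
Its weakest points would be:
- The carboxylation of A1: hot aqueous base would act on an air-sensitive triol, and the acid A2 would decarboxylate and oxidise easily, so it could not be stored.
- The esterification of A2 with A3: a carboxyl flanked by OH and CH3 would have to acylate a phenol with five free hydroxyls in the flask, by a boron double role that has no precedent, and it would consume both finished arenes in the last step.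
- A rescue by benzylating A2 would add three or four steps that build no skeleton.

Plan of the new route. The ester C–O bond is not the strategic cut; two C–C bonds of ring A are cut instead, C1′–C2′ and C5′–C6′.
Ring A allows this because C1′ (bearing the carboxyl) and C6′ (bearing the methyl) are the two sp carbons of a but-2-ynoate, while C2′, C3′, C4′, C5′ carry O, O, O, H, which is the pattern of the bis(silyl) dienol ether of a 2-alkoxyacetoacetate.
Ring B is bought and its O4 is acylated first with the small, unhindered but-2-ynoic acid; ring A is then built last, around the ester that already exists, by Diels–Alder reaction and loss of ethanol.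
No pyrogallol is carboxylated, no free trihydroxy acid exists, and the hindered aryl ester is never made by acylation; a single benzyl ether is the only protecting group.

Key step: step 4

Remark: methyl 2,4-dihydroxy-3,6-dimethylbenzoate, but-2-ynoic acid, ethyl 2-diazo-3-oxobutanoate and benzyl alcohol are taken as purchased. The racemic stereocentres of the α-benzyloxy ketoester and of the cycloadduct, and the double-bond geometry of the silyl enol ethers, are left undefined because all are lost on aromatisation; the target has no stereocentre.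

Step 1
Reactants: 1 methyl 2,4-dihydroxy-3,6-dimethylbenzoate; 2 but-2-ynoic acid
Product: 3 methyl 4-(but-2-ynoyloxy)-2-hydroxy-3,6-dimethylbenzoate
Conditions: 2 (1.1 equiv), DCC (1.15 equiv), DMAP (5 mol %), CH2Cl2, 0 °C → rt
Reagents that add atoms: none
Why: Steglich esterification of an unhindered alkynoic acid; only the 4-OH of 1 is free, the 2-OH being hydrogen-bonded to the ester carbonyl and flanked by two substituents, so monoacylation at O4 is expected, and no stereocentre is formed.

Step 2
Reactants: 4 ethyl 2-diazo-3-oxobutanoate; 5 benzyl alcohol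
Product: 6 ethyl 2-(benzyloxy)-3-oxobutanoate (racemic)
Conditions: Rh2(OAc)4 (1 mol %), 5 (1.5 equiv), CH2Cl2, 40 °C, slow addition of 4
Reagents that add atoms: none
Why: Rhodium-carbenoid O–H insertion (oxonium ylide, then 1,2-proton shift) places the future C3′ oxygen as a benzyl ether; the new stereocentre is racemic and is erased by enolisation in step 3.

Step 3
Reactants: 6 ethyl 2-(benzyloxy)-3-oxobutanoate
Product: 8 2-(benzyloxy)-1-ethoxy-1,3-bis(trimethylsilyloxy)buta-1,3-diene, via silyl enol ether 7 (not isolated)
Conditions: TMSCl, Et3N, PhMe, rt; filter under Ar, concentrate; then LiN(iPr)2 (LDA), THF, −78 °C; TMSCl, −78 → 0 °C; used crude after filtration from hexane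
Reagents that add atoms: chlorotrimethylsilane, C[Si](C)(C)Cl
Why: Two-stage enol silylation as used for 1-alkoxy-1,3-bis(silyloxy)dienes: soft enolisation gives the conjugated enol ether 7, whose γ-methyl is then deprotonated kinetically and the vinylogous enolate silylated on the ester oxygen; the double-bond geometry is of no consequence.

Step 4
Reactants: 3 methyl 4-(but-2-ynoyloxy)-2-hydroxy-3,6-dimethylbenzoate; 8 2-(benzyloxy)-1-ethoxy-1,3-bis(trimethylsilyloxy)buta-1,3-diene
Product: 12 methyl 4-{[3-(benzyloxy)-2,4-dihydroxy-6-methylbenzoyl]oxy}-2-hydroxy-3,6-dimethylbenzoate, via trimethylsilyl ether 9 (not isolated), via cyclohexadiene cycloadduct 10 (not isolated), via tris(silyl) arene 11 (not isolated)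
Conditions: 3, BSA (N,O-bis(trimethylsilyl)acetamide, 1.5 equiv), PhMe, 80 °C, 1 h; then 8 (3 equiv), 110–120 °C, sealed tube, 24–48 h; then 1 M HCl, THF, 0 °C → rt
Reagents that add atoms: none
Why: A thermal Diels–Alder reaction of normal electron demand joins the electron-rich diene 8 to the acceptor alkyne of 9: the CH2 terminus C4 of the diene (largest HOMO coefficient, since the 3-silyloxy group and the ketene acetal both push towards it) bonds to the β-carbon of the butynoate (largest LUMO coefficient) and the ketene acetal carbon C1 bonds to the α-carbon, so that in 10 the carboxyl-bearing carbon C1′ lies next to the acetal carbon C2′ and the methyl-bearing carbon C6′ next to the CH2 C5′. The closest known reaction type is the cycloaddition–elimination of 1-alkoxy-1,3-bis(silyloxy)buta-1,3-dienes with acetylenic esters to give 2,4-dihydroxybenzoates, and the benzannulation of macrocyclic alk-2-ynoate lactones with bis(silyloxy)dienes used for resorcylic macrolides. Ring A is closed by an intermolecular [4+2] cycloaddition that forms C1′–C2′ and C5′–C6′ in one operation; 10 then loses ethanol from C2′ together with a hydrogen of C5′ (1,4-elimination, driven by aromatisation) to give 11, and dilute acid removes the three O–Si groups. No stereocentre remains, the one in 10 being destroyed. The step needs regioselectivity, secured by the matched polarisation of both partners (the 2-benzyloxy group, the only donor pushing the other way, is outweighed by three oxygen donors), and chemoselectivity: the chelated phenol is masked as its silyl ether so that it cannot protonate the ketene acetal, silyl enol ethers do not acylate aryl or methyl esters without a Lewis acid, and the benzoate carbonyls are not dienophiles. The precursor pair 3 and 8 holds one benzene ring and no hindered ester, whereas the product holds the complete depside.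

Step 5
Reactants: 12 methyl 4-{[3-(benzyloxy)-2,4-dihydroxy-6-methylbenzoyl]oxy}-2-hydroxy-3,6-dimethylbenzoate
Product: 13 methyl 2-hydroxy-3,6-dimethyl-4-[(2,3,4-trihydroxy-6-methylbenzoyl)oxy]benzoate
Conditions: H2 (1 atm), 10% Pd/C, EtOAc, rt; filtration and concentration under Ar
Reagents that add atoms: none
Why: Catalytic hydrogenolysis of the benzyl aryl ether under neutral conditions, to which the aryl ester, the methyl ester and both arenes are inert; no base is present that could cleave the depside or promote oxidation of the pyrogallol.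

Compound list
1 | methyl 2,4-dihydroxy-3,6-dimethylbenzoate | COC(=O)c1c(C)cc(O)c(C)c1O | starting material
2 | but-2-ynoic acid | CC#CC(=O)O | starting material
3 | methyl 4-(but-2-ynoyloxy)-2-hydroxy-3,6-dimethylbenzoate | COC(=O)c1c(C)cc(OC(=O)C#CC)c(C)c1O | intermediate
4 | ethyl 2-diazo-3-oxobutanoate | CCOC(=O)C(=[N+]=[N-])C(C)=O | starting material
5 | benzyl alcohol | OCc1ccccc1 | starting material
6 | ethyl 2-(benzyloxy)-3-oxobutanoate (racemic) | CCOC(=O)C(OCc1ccccc1)C(C)=O | intermediate
7 | ethyl 2-(benzyloxy)-3-(trimethylsilyloxy)but-2-enoate | CCOC(=O)C(OCc1ccccc1)=C(C)O[Si](C)(C)C | intermediate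
8 | 2-(benzyloxy)-1-ethoxy-1,3-bis(trimethylsilyloxy)buta-1,3-diene | C=C(O[Si](C)(C)C)C(OCc1ccccc1)=C(OCC)O[Si](C)(C)C | intermediate
9 | methyl 4-(but-2-ynoyloxy)-3,6-dimethyl-2-(trimethylsilyloxy)benzoate | COC(=O)c1c(C)cc(OC(=O)C#CC)c(C)c1O[Si](C)(C)C | intermediate
10 | methyl 4-{[5-(benzyloxy)-6-ethoxy-2-methyl-4,6-bis(trimethylsilyloxy)cyclohexa-1,4-diene-1-carbonyl]oxy}-3,6-dimethyl-2-(trimethylsilyloxy)benzoate (racemic) | CCOC1(O[Si](C)(C)C)C(OCc2ccccc2)=C(O[Si](C)(C)C)CC(C)=C1C(=O)Oc1cc(C)c(C(=O)OC)c(O[Si](C)(C)C)c1C | intermediate
11 | methyl 4-{[3-(benzyloxy)-6-methyl-2,4-bis(trimethylsilyloxy)benzoyl]oxy}-3,6-dimethyl-2-(trimethylsilyloxy)benzoate | COC(=O)c1c(C)cc(OC(=O)c2c(C)cc(O[Si](C)(C)C)c(OCc3ccccc3)c2O[Si](C)(C)C)c(C)c1O[Si](C)(C)C | intermediate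
12 | methyl 4-{[3-(benzyloxy)-2,4-dihydroxy-6-methylbenzoyl]oxy}-2-hydroxy-3,6-dimethylbenzoate | COC(=O)c1c(C)cc(OC(=O)c2c(C)cc(O)c(OCc3ccccc3)c2O)c(C)c1O | intermediate
13 | methyl 2-hydroxy-3,6-dimethyl-4-[(2,3,4-trihydroxy-6-methylbenzoyl)oxy]benzoate | COC(=O)c1c(C)cc(OC(=O)c2c(C)cc(O)c(O)c2O)c(C)c1O | target

Total step count: 5. Longest linear sequence: 4 steps (4 → 6 → 8 → 12 → 13).

Steps most likely to fail

Step 4. The cycloaddition to the methyl-substituted, singly activated triple bond may be slower than the thermal decay of the ketene acetal diene (silyl migration to carbon, protonolysis), so that the diene is consumed before the alkyne. The fallback sets out from 1 and comes back at 12, replacing the alkyne by an allene as the 2π partner. Phenol 1 would be acylated with but-3-ynoic acid (DCC, CH2Cl2, 0 °C) to methyl 4-(but-3-ynoyloxy)-2-hydroxy-3,6-dimethylbenzoate F1. Catalytic Et3N should isomerise this to methyl 4-(buta-2,3-dienoyloxy)-2-hydroxy-3,6-dimethylbenzoate F2, which BSA would convert to methyl 4-(buta-2,3-dienoyloxy)-3,6-dimethyl-2-(trimethylsilyloxy)benzoate F3. The conjugated C2=C3 bond of the allene, a much better dienophile than the alkyne, should take up diene 8 at 20–60 °C in the same orientation to give the exo-methylene cyclohexene adduct F4. Dilute acid should then expel ethanol, move the exocyclic double bond into the ring and remove the silyl groups, arriving at 12.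

Step 3. The dienolate may be silylated at carbon instead of oxygen, the benzylic position may be deprotonated, or the ketene acetal may be hydrolysed during isolation. The fallback sets out from benzyl alcohol 5 and from 9 (made from 3 as in step 4) and comes back at 11; it uses a cyclic diene made only of ketone silyl enol ethers and aromatises by cycloreversion. 5,5-Dimethylcyclohexane-1,3-dione F5 would undergo diazo transfer (4-acetamidobenzenesulfonyl azide, Et3N, MeCN) to 2-diazo-5,5-dimethylcyclohexane-1,3-dione F6. O–H insertion into 5 with Rh2(OAc)4 should then give 2-(benzyloxy)-5,5-dimethylcyclohexane-1,3-dione F7. TMSOTf and Et3N in Et2O should convert this into 2-(benzyloxy)-5,5-dimethyl-1,3-bis(trimethylsilyloxy)cyclohexa-1,3-diene F8, which is locked s-cis and stable to heat. Heating this diene with 9 at 140–160 °C should give, with the same orientation, the bicyclo[2.2.2]octadiene adduct F9, which would lose 2-methylpropene by retro-Diels–Alder reaction (Alder–Rickert) and so arrive at 11; the hydrolysis of 11 to 12 is that of step 4. This diene would also serve if the cycloaddition of step 4 fails with both dienophiles.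

Step 2. The rhodium carbenoid may be diverted into Wolff rearrangement, dimerisation or insertion into adventitious water. The fallback sets out from 5 and comes back at 6, forming the C2–C3 bond of the ketoester instead of the C–O bond. Benzyl alcohol 5 would be alkylated with ethyl bromoacetate (NaH, THF) to ethyl 2-(benzyloxy)acetate F10. Its lithium enolate (LDA, 2 equiv, THF, −78 °C) would be acylated with N-methoxy-N-methylacetamide in a crossed Claisen-type condensation and quenched with dilute HCl to give 6.

Further compounds
F1 | step 4 | methyl 4-(but-3-ynoyloxy)-2-hydroxy-3,6-dimethylbenzoate | COC(=O)c1c(C)cc(OC(=O)CC#C)c(C)c1O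
F2 | step 4 | methyl 4-(buta-2,3-dienoyloxy)-2-hydroxy-3,6-dimethylbenzoate | COC(=O)c1c(C)cc(OC(=O)C=C=C)c(C)c1O
F3 | step 4 | methyl 4-(buta-2,3-dienoyloxy)-3,6-dimethyl-2-(trimethylsilyloxy)benzoate | COC(=O)c1c(C)cc(OC(=O)C=C=C)c(C)c1O[Si](C)(C)C
F4 | step 4 | methyl 4-{[3-(benzyloxy)-2-ethoxy-6-methylidene-2,4-bis(trimethylsilyloxy)cyclohex-3-ene-1-carbonyl]oxy}-3,6-dimethyl-2-(trimethylsilyloxy)benzoate (mixture of stereoisomers) | C=C1CC(O[Si](C)(C)C)=C(OCc2ccccc2)C(OCC)(O[Si](C)(C)C)C1C(=O)Oc1cc(C)c(C(=O)OC)c(O[Si](C)(C)C)c1C
F5 | step 3 | 5,5-dimethylcyclohexane-1,3-dione | CC1(C)CC(=O)CC(=O)C1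
F6 | step 3 | 2-diazo-5,5-dimethylcyclohexane-1,3-dione | CC1(C)CC(=O)C(=[N+]=[N-])C(=O)C1
F7 | step 3 | 2-(benzyloxy)-5,5-dimethylcyclohexane-1,3-dione | CC1(C)CC(=O)C(OCc2ccccc2)C(=O)C1
F8 | step 3 | 2-(benzyloxy)-5,5-dimethyl-1,3-bis(trimethylsilyloxy)cyclohexa-1,3-diene | CC1(C)CC(O[Si](C)(C)C)=C(OCc2ccccc2)C(O[Si](C)(C)C)=C1
F9 | step 3 | methyl 4-{[6-(benzyloxy)-3,8,8-trimethyl-1,5-bis(trimethylsilyloxy)bicyclo[2.2.2]octa-2,5-diene-2-carbonyl]oxy}-3,6-dimethyl-2-(trimethylsilyloxy)benzoate (racemic) | C[Si](C)(C)OC12CC(C)(C)C(C(C)=C1C(=O)Oc1cc(C)c(C(=O)OC)c(O[Si](C)(C)C)c1C)C(O[Si](C)(C)C)=C2OCc1ccccc1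
F10 | step 2 | ethyl 2-(benzyloxy)acetate | CCOC(=O)COCc1ccccc1
A1 | direct plan | 5-methylbenzene-1,2,3-triol | Cc1cc(O)c(O)c(O)c1
A2 | direct plan | 2,3,4-trihydroxy-6-methylbenzoic acid | Cc1cc(O)c(O)c(O)c1C(=O)O
A3 | direct plan | methyl 2,4-dihydroxy-3,6-dimethylbenzoate | COC(=O)c1c(C)cc(O)c(C)c1O
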